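**Plan**

1. Ring numbering used throughout: C1 (CH–isobutyryl), C2 (C=O), C3 (prenyl carbinol), C4 (C=O), C5 (CH–prenyl), C6 (CH2), C7 (CH–prenyl), C8 (quaternary: methyl and 4-methylpent-3-enyl).
2. Retrosynthesis: first the acyl C–C bond at C1 (aldol, then oxidation), the C3–O and C3–prenyl bonds (enolate chemistry of the C2/C4 1,3-diketone) and the C5–C6 saturation (conjugate reduction) are removed. Then C7–C8 is cut while C2–C5 is re-formed (retro oxy-Cope), then C1–C2 (alkenylmetal plus cyclobutanone), then C2–C3 and C4–C5 (ketene plus ketene acetal).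
3. Enabling feature: the adjacent stereocentres C7 and C8 lie across the ring from the C2–C3–C4–C5 segment. C2 and C5 can therefore be tied into a cyclobutane that carries a Z alkenyl group (C1=C8) on the carbinol carbon C2 and an E alkenyl group (C6=C7) on C5, a cis-1,2-dialkenylcyclobutanol.
4. Forward: the four-membered ring C2–C3–C4–C5 is made first by [2+2] cycloaddition, the Z alkenyl unit is added to its ketone, and the cyclooctane (the only ring of the target) arises by four-carbon ring expansion. The periphery follows.
5. Stereochemistry: C7/C8 relative configuration comes from the two alkene geometries in a boat transition state. The absolute configuration comes from C5 of the cyclobutane (separation of the diastereomeric (R,R)-butane-2,3-diol ketals) and from C2 (facial addition). C3 comes from face-selective enolate hydroxylation, and C5 and C1 from protonation or equilibration of α-carbonyl centres.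

Key step: step 9

Remark: C1 and C5 are enolisable α-carbonyl centres; their natural configurations (isobutyryl cis to the C8 methyl group, C5 prenyl trans to the C7 prenyl group) are taken to be the thermodynamically preferred ones and are left to protonation or equilibration.

**Route**

Step 1
Reactants: 1 5-bromo-2-methylpent-2-ene; 2 propyne
Product: 5 (1Z)-1-iodo-2,6-dimethylhepta-1,5-diene, via alkylmagnesium bromide 3 (not isolated), via alkenylcopper 4 (not isolated)
Conditions: Mg, Et2O; CuBr·SMe2, Et2O/Me2S, −45 °C; propyne, −25 °C; I2, −50 → 0 °C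
Reagents that add atoms: iodine, II
Why: Normant carbocupration adds the alkylcopper reagent syn across propyne with the alkyl group on the internal carbon and copper on the terminal one, so chain and metal are cis, and iodinolysis with retention should give the Z iodide that later becomes the Z C1=C8 alkene.

Step 2
Reactants: 6 5-methylhex-4-enal; 7 malonic acid
Product: 8 (3E)-7-methylocta-3,6-dienoic acid
Conditions: piperidinium acetate (cat.), DMSO, 100 °C
Reagents that add atoms: none
Why: The Knoevenagel–Doebner condensation run with piperidinium acetate in DMSO is the deconjugative variant that should deliver the (E)-alk-3-enoic acid after decarboxylation, which fixes the E geometry of the future C6=C7 alkene.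

Step 3
Reactants: 8 (3E)-7-methylocta-3,6-dienoic acid; 9 1-bromo-3-methylbut-2-ene
Product: 11 (3E)-7-methyl-2-(3-methylbut-2-enyl)octa-3,6-dienoic acid (racemic), via dilithium dienediolate 10 (not isolated)
Conditions: LiN(iPr)2 (2.2 equiv), THF, −78 → −20 °C; 9, −78 → 0 °C; aq. HCl work-up
Reagents that add atoms: none
Why: α-Alkylation of a carboxylic acid dianion, in which the lithium dienediolate should react with the allylic bromide at its α-carbon in an SN2 reaction while the C3=C4 bond keeps its E geometry; the new α-centre is racemic and becomes the sp2 ketene carbon in step 7.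

Step 4
Reactants: 11 (3E)-7-methyl-2-(3-methylbut-2-enyl)octa-3,6-dienoic acid
Product: 12 (3E)-7-methyl-2-(3-methylbut-2-enyl)octa-3,6-dienoyl chloride (racemic, used crude)
Conditions: (COCl)2, DMF (cat.), CH2Cl2, 0 °C → rt
Reagents that add atoms: oxalyl chloride, O=C(Cl)C(=O)Cl
Why: Acid chloride formation with oxalyl chloride under chloroiminium (Vilsmeier-type) catalysis proceeds at 0 °C, where the trisubstituted and skipped alkenes should not be touched.

Step 5
Reactants: 13 (2R,3R)-butane-2,3-diol; 14 2-bromo-1,1-diethoxyethane
Product: 15 (4R,5R)-2-(bromomethyl)-4,5-dimethyl-1,3-dioxolane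
Conditions: TsOH·H2O (cat.), neat, 110 °C, EtOH distilled off
Reagents that add atoms: none
Why: Acid-catalysed transacetalisation driven by removal of ethanol gives the dioxolane without touching the two carbinol stereocentres, and the C2 symmetry of the diol means no new stereocentre arises.

Step 6
Reactants: 15 (4R,5R)-2-(bromomethyl)-4,5-dimethyl-1,3-dioxolane
Product: 16 (4R,5R)-4,5-dimethyl-2-methylidene-1,3-dioxolane
Conditions: KOtBu, THF, 0 °C → rt; distillation
Reagents that add atoms: none
Why: E2 dehydrobromination of a 2-(bromomethyl)-1,3-dioxolane with tert-butoxide is the classical entry to cyclic ketene acetals.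

Step 7
Reactants: 12 (3E)-7-methyl-2-(3-methylbut-2-enyl)octa-3,6-dienoyl chloride; 16 (4R,5R)-4,5-dimethyl-2-methylidene-1,3-dioxolane
Product: 18 (1S,6R,7R)-6,7-dimethyl-1-(3-methylbut-2-enyl)-1-[(1E)-5-methylhexa-1,4-dienyl]-5,8-dioxaspiro[3.4]octan-2-one (spiro C1 = ring C5, spiro C2 = ring C2), via vinylketene 17 (not isolated)
Conditions: Et3N (1.5 equiv), 16 (2 equiv), hexane, 60 °C, slow addition of 12; chromatographic separation of the two C5 epimers
Reagents that add atoms: none
Why: Dehydrochlorination gives the alkyl(vinyl)ketene 17, which should add the electron-rich ketene acetal in the stepwise polar [2+2] cycloaddition typical of ketenes (acetal CH2 to the ketene carbonyl carbon, then enolate carbon C5 to the dioxolanylium carbon C4), giving the 3,3-dialkoxycyclobutanone regiochemistry across the ketene C=C and not the vinyl group; the C2-symmetric ketal leaves C4 non-stereogenic, little facial bias is expected at the new quaternary centre C5, and the two C5 epimers are separated as diastereomers.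

Step 8
Reactants: 5 (1Z)-1-iodo-2,6-dimethylhepta-1,5-diene; 18 (1S,6R,7R)-6,7-dimethyl-1-(3-methylbut-2-enyl)-1-[(1E)-5-methylhexa-1,4-dienyl]-5,8-dioxaspiro[3.4]octan-2-one
Product: 21 (1S,2S,6R,7R)-2-[(1Z)-2,6-dimethylhepta-1,5-dienyl]-6,7-dimethyl-1-(3-methylbut-2-enyl)-1-[(1E)-5-methylhexa-1,4-dienyl]-5,8-dioxaspiro[3.4]octan-2-ol (the two alkenyl groups cis), via alkenyllithium 19 (not isolated), via alkenylcerium dichloride 20 (not isolated)
Conditions: t-BuLi (2 equiv), Et2O, −78 °C; CeCl3, THF, −78 °C; 18, −78 °C; H2O quench
Reagents that add atoms: none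
Why: Iodine–lithium exchange with retention of the Z geometry and transmetalation to the weakly basic organocerium reagent should give clean 1,2-addition to the strained ketone without enolisation toward the ketal; the new C2 carbinol centre is set by attack anti to the sp3-branched prenyl arm and syn to the flatter alkenyl group on C5, which is expected to favour the cis-dialkenyl isomer, the trans isomer being removed by chromatography.

Step 9
Reactants: 21 (1S,2S,6R,7R)-2-[(1Z)-2,6-dimethylhepta-1,5-dienyl]-6,7-dimethyl-1-(3-methylbut-2-enyl)-1-[(1E)-5-methylhexa-1,4-dienyl]-5,8-dioxaspiro[3.4]octan-2-ol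
Product: 24 silyl enol ether, (7S,8R)-2-(trimethylsilyloxy)cycloocta-1,5-diene in ring numbering, with the (4R,5R)-4,5-dimethyl-1,3-dioxolane spiro at C4, prenyl on C5 and C7, methyl and 4-methylpent-3-enyl on C8, via potassium alkoxide 22 (not isolated), via potassium enolate 23 (not isolated)
Conditions: KH, 18-crown-6, THF, 0 °C → rt; then Me3SiCl/Et3N, −78 °C
Reagents that add atoms: chlorotrimethylsilane, C[Si](C)(C)Cl
Why: KH with 18-crown-6 gives the dissociated potassium alkoxide at C2, whose oxyanion weakens the adjacent C2–C5 bond and triggers a concerted suprafacial [3,3] shift over C8=C1–C2–C5–C6=C7 in which C7–C8 forms as C2–C5 breaks, and the resulting C1=C2 potassium enolate is silylated on oxygen before it can equilibrate toward C3. The closest known reaction is the anionic oxy-Cope rearrangement of cis-1,2-dialkenylcyclobutanols to cyclooctenones. The eight-membered ring is not closed end to end but arises by four-carbon ring expansion of the cyclobutane, the new C7–C8 bond closing it while the cyclobutane bond opens, so both ring alkenes (C1=C2 and C5=C6) are necessarily cis within the ring. The cis arrangement on the four-membered ring allows only a boat transition state, in which the E C6=C7 alkene places hydrogen inside and the prenyl CH2 outside on C7 and the Z C1=C8 alkene places the 4-methylpent-3-enyl chain inside and the methyl group outside on C8, so methyl and prenyl end up cis across the new bond, while the absolute configuration is transferred from C2 and C5 of the cyclobutane, which themselves become sp2. The step needs the concerted path to win over heterolytic C2–C5 fragmentation and over a [1,3] shift, which the cis disposition of the alkenyl groups, the release of ring strain and the formation of an enolate should secure, and the absence of a proton source keeps the enolate regiochemistry.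

Step 10
Reactants: 24 silyl enol ether; 25 2-methylpropanal
Product: 27 aldol, 24 with C2 as ketone and CH(OH)CH(CH3)2 on C1 (major diastereomer; C1 and carbinol configuration not assigned), via lithium enolate 26 (not isolated)
Conditions: MeLi, THF, 0 °C; 25, −78 °C; AcOH quench at −78 °C
Reagents that add atoms: none
Why: Methyllithium cleaves the O–Si bond to give the regiodefined C1=C2 lithium enolate, which should add to the aldehyde in an aldol reaction through a closed six-membered transition state; the stereocentres created at C1 and at the carbinol carbon are temporary, the major diastereomer is carried on, and both centres are erased or equilibrated in step 17.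

Step 11
Reactants: 27 aldol
Product: 28 tert-butyldimethylsilyl ether of 27
Conditions: TBSOTf, 2,6-lutidine, CH2Cl2, −78 °C
Reagents that add atoms: tert-butyldimethylsilyl trifluoromethanesulfonate, CC(C)(C)[Si](C)(C)OS(=O)(=O)C(F)(F)F
Why: Silylation of the hindered secondary alcohol with a silyl triflate and 2,6-lutidine gives a TBS ether that blocks retro-aldol cleavage and keeps the side chain free of acidic protons through steps 12 to 15.

Step 12
Reactants: 28 TBS ether
Product: 29 (7S,8R)-cyclooct-5-ene-2,4-dione in ring numbering (C2 and C4 ketones, C5=C6), side chain CH(OTBS)CH(CH3)2 on C1, other substituents as in 28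
Conditions: TsOH·H2O (0.1 equiv), THF–H2O, rt
Reagents that add atoms: water, O
Why: Acid-catalysed ketal hydrolysis, made easy by the β-carbonyl group and the allylic position of C4, should unmask the C2/C4 1,3-diketone and bring the C5=C6 alkene into conjugation while the TBS ether and the trisubstituted alkenes survive the dilute acid.

Step 13
Reactants: 29 enedione; 30 3-methylbut-2-enyl acetate
Product: 31 C3-prenyl enedione (29 with 3-methylbut-2-enyl on C3; C3 enolisable)
Conditions: Pd(PPh3)4 (5 mol %), Et3N, 30 (1.0 equiv), THF, 40 °C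
Reagents that add atoms: none
Why: In this Tsuji–Trost allylation the soft diketonate should attack the unsubstituted terminus of the 1,1-dimethylallyl palladium complex to place a linear prenyl group on C3, any O-prenyl enol ether being re-ionised by zerovalent palladium and funnelled to the C-alkylated product; C3 stays enolisable, so no configuration is fixed yet.

Step 14
Reactants: 31 C3-prenyl enedione
Product: 33 3-hydroxy-3-prenyl enedione (C3 hydroxyl on the ring face of the C8 methyl group, as in the target), via potassium diketonate 32 (not isolated)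
Conditions: KN(SiMe3)2 (1.05 equiv), THF, −78 °C; 3-phenyl-2-(phenylsulfonyl)oxaziridine, −78 → −40 °C; AcOH quench
Reagents that add atoms: 3-phenyl-2-(phenylsulfonyl)oxaziridine, O=S(=O)(c1ccccc1)N1OC1c1ccccc1
Why: In this Davis enolate oxidation the potassium diketonate attacks the oxaziridine oxygen, an oxidant that should leave the isolated alkenes alone, and the quaternary C3 carbinol is set by substrate control, the oxidant being expected to approach the planar C2–C3–C4 unit on the ring face that carries the C8 methyl group, away from the larger 4-methylpent-3-enyl chain on the opposite face.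

Step 15
Reactants: 33 3-hydroxy-3-prenyl enedione
Product: 34 (3R,5S,7S,8R)-3-hydroxycyclooctane-2,4-dione in ring numbering (C5–C6 saturated, C5 prenyl trans to C7 prenyl), C1 side chain still CH(OTBS)CH(CH3)2
Conditions: [(Ph3P)CuH]6, H2O, benzene–THF, rt
Reagents that add atoms: none
Why: Copper hydride conjugate reduction delivers hydride to C6 of the enone only, isolated alkenes and saturated ketones being inert to this reagent; the C5 stereocentre arises on protonation of the copper enolate and, being α to the C4 ketone, can be equilibrated with a mild base toward the 5,7-trans arrangement if kinetic protonation is unselective.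

Step 16
Reactants: 34 silyl ether
Product: 35 (3R,5S,7S,8R)-diol, 34 with free CH(OH)CH(CH3)2 on C1
Conditions: HF·pyridine, pyridine, THF, 0 °C → rt
Reagents that add atoms: none
Why: Silyl ether cleavage with buffered HF–pyridine is acidic enough to spare the β-hydroxy ketone from retro-aldol cleavage and the tertiary α-ketol from rearrangement.

Step 17
Reactants: 35 diol
Product: 36 hyphenrone F, (2R,4R,5R,6S,8S)-2-hydroxy-5-methyl-2,6,8-tris(3-methylbut-2-enyl)-5-(4-methylpent-3-enyl)-4-(2-methylpropanoyl)cyclooctane-1,3-dione
Conditions: Dess–Martin periodinane, pyridine, CH2Cl2, 0 °C → rt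
Reagents that add atoms: none
Why: Dess–Martin oxidation converts the secondary alcohol into the ketone of the β-diketone while the tertiary C3 carbinol cannot react, and C1, now flanked by two carbonyl groups, should settle through its enol in the natural configuration with the isobutyryl group cis to the C8 methyl group.

**Compound list**

1 | 5-bromo-2-methylpent-2-ene | CC(C)=CCCBr | starting material
2 | propyne | CC#C | starting material
3 | (4-methylpent-3-enyl)magnesium bromide | CC(C)=CCC[Mg]Br | intermediate
4 | [(1Z)-2,6-dimethylhepta-1,5-dienyl]copper (MgBr2 complex, copper cis to the chain) | CC(C)=CCC/C(C)=C\[Cu] | intermediate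
5 | (1Z)-1-iodo-2,6-dimethylhepta-1,5-diene | CC(C)=CCC/C(C)=C\I | intermediate
6 | 5-methylhex-4-enal | CC(C)=CCCC=O | starting material
7 | malonic acid | OC(=O)CC(=O)O | starting material
8 | (3E)-7-methylocta-3,6-dienoic acid | CC(C)=CC/C=C/CC(=O)O | intermediate
9 | 1-bromo-3-methylbut-2-ene | CC(C)=CCBr | starting material
10 | dilithium (3E)-7-methylocta-1,3,6-triene-1,1-diolate | CC(C)=CC/C=C/C=C([O-])[O-].[Li+].[Li+] | intermediate
11 | (3E)-7-methyl-2-(3-methylbut-2-enyl)octa-3,6-dienoic acid (racemic) | CC(C)=CC/C=C/C(CC=C(C)C)C(=O)O | intermediate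
12 | (3E)-7-methyl-2-(3-methylbut-2-enyl)octa-3,6-dienoyl chloride (racemic) | CC(C)=CC/C=C/C(CC=C(C)C)C(Cl)=O | intermediate
13 | (2R,3R)-butane-2,3-diol | C[C@@H](O)[C@@H](C)O | starting material
14 | 2-bromo-1,1-diethoxyethane | CCOC(CBr)OCC | starting material
15 | (4R,5R)-2-(bromomethyl)-4,5-dimethyl-1,3-dioxolane | BrCC1O[C@H](C)[C@@H](C)O1 | intermediate
16 | (4R,5R)-4,5-dimethyl-2-methylidene-1,3-dioxolane | C=C1O[C@H](C)[C@@H](C)O1 | intermediate
17 | (3E)-7-methyl-2-(3-methylbut-2-enyl)octa-1,3,6-trien-1-one (vinylketene) | CC(C)=CC/C=C/C(CC=C(C)C)=C=O | intermediate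
18 | (1S,6R,7R)-6,7-dimethyl-1-(3-methylbut-2-enyl)-1-[(1E)-5-methylhexa-1,4-dienyl]-5,8-dioxaspiro[3.4]octan-2-one | O=C1CC2(O[C@H](C)[C@@H](C)O2)[C@@]1(CC=C(C)C)/C=C/CC=C(C)C | intermediate
19 | [(1Z)-2,6-dimethylhepta-1,5-dienyl]lithium | CC(C)=CCC/C(C)=C\[Li] | intermediate
20 | [(1Z)-2,6-dimethylhepta-1,5-dienyl]cerium dichloride | CC(C)=CCC/C(C)=C\[Ce](Cl)Cl | intermediate
21 | (1S,2S,6R,7R)-2-[(1Z)-2,6-dimethylhepta-1,5-dienyl]-6,7-dimethyl-1-(3-methylbut-2-enyl)-1-[(1E)-5-methylhexa-1,4-dienyl]-5,8-dioxaspiro[3.4]octan-2-ol (alkenyl groups cis) | CC(C)=CCC/C(C)=C\[C@@]1(O)CC2(O[C@H](C)[C@@H](C)O2)[C@@]1(CC=C(C)C)/C=C/CC=C(C)C | intermediate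
22 | potassium alkoxide of 21 | CC(C)=CCC/C(C)=C\[C@@]1([O-])CC2(O[C@H](C)[C@@H](C)O2)[C@@]1(CC=C(C)C)/C=C/CC=C(C)C.[K+] | intermediate
23 | potassium C1=C2 enolate of the (7S,8R)-cyclooct-5-en-2-one 4-ketal (ring numbering) | [K+].[O-]/C1=C/[C@](C)(CCC=C(C)C)[C@@H](CC=C(C)C)/C=C(/CC=C(C)C)C2(O[C@H](C)[C@@H](C)O2)C1 | intermediate
24 | (7S,8R)-2-(trimethylsilyloxy)cycloocta-1,5-diene (ring numbering, both ring alkenes cis in the ring) with spiro (4R,5R)-4,5-dimethyl-1,3-dioxolane at C4, 3-methylbut-2-enyl on C5 and C7, methyl and 4-methylpent-3-enyl on C8 | C[Si](C)(C)O/C1=C/[C@](C)(CCC=C(C)C)[C@@H](CC=C(C)C)/C=C(/CC=C(C)C)C2(O[C@H](C)[C@@H](C)O2)C1 | intermediate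
25 | 2-methylpropanal | CC(C)C=O | starting material
26 | lithium C1=C2 enolate corresponding to 24 | [Li+].[O-]/C1=C/[C@](C)(CCC=C(C)C)[C@@H](CC=C(C)C)/C=C(/CC=C(C)C)C2(O[C@H](C)[C@@H](C)O2)C1 | intermediate
27 | aldol: (7S,8R)-1-(1-hydroxy-2-methylpropyl)cyclooct-5-en-2-one 4-[(4R,5R)-4,5-dimethyl-1,3-dioxolane] ketal, substituents on C5, C7, C8 as in 24 (C1 and carbinol configuration not assigned) | O=C1C(C(O)C(C)C)[C@](C)(CCC=C(C)C)[C@@H](CC=C(C)C)/C=C(/CC=C(C)C)C2(O[C@H](C)[C@@H](C)O2)C1 | intermediate
28 | tert-butyldimethylsilyl ether of 27 | O=C1C(C(O[Si](C)(C)C(C)(C)C)C(C)C)[C@](C)(CCC=C(C)C)[C@@H](CC=C(C)C)/C=C(/CC=C(C)C)C2(O[C@H](C)[C@@H](C)O2)C1 | intermediate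
29 | (7S,8R)-1-[1-(tert-butyldimethylsilyloxy)-2-methylpropyl]-8-methyl-5,7-bis(3-methylbut-2-enyl)-8-(4-methylpent-3-enyl)cyclooct-5-ene-2,4-dione (ring numbering) | O=C1C(C(O[Si](C)(C)C(C)(C)C)C(C)C)[C@](C)(CCC=C(C)C)[C@@H](CC=C(C)C)/C=C(/CC=C(C)C)C(=O)C1 | intermediate
30 | 3-methylbut-2-enyl acetate | CC(C)=CCOC(C)=O | starting material
31 | 29 with an additional 3-methylbut-2-enyl group on C3 (C3 enolisable) | O=C1C(C(O[Si](C)(C)C(C)(C)C)C(C)C)[C@](C)(CCC=C(C)C)[C@@H](CC=C(C)C)/C=C(/CC=C(C)C)C(=O)C1CC=C(C)C | intermediate
32 | potassium C2/C4 diketonate of 31 | O=C1C(C(O[Si](C)(C)C(C)(C)C)C(C)C)[C@](C)(CCC=C(C)C)[C@@H](CC=C(C)C)/C=C(/CC=C(C)C)C([O-])=C1CC=C(C)C.[K+] | intermediate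
33 | 31 with hydroxyl on C3, C3 configured as in the target (hydroxyl on the face of the C8 methyl group) | CC(C)=CCC[C@]1(C)[C@@H](CC=C(C)C)/C=C(/CC=C(C)C)C(=O)[C@](O)(CC=C(C)C)C(=O)C1C(O[Si](C)(C)C(C)(C)C)C(C)C | intermediate
34 | (3R,5S,7S,8R)-1-[1-(tert-butyldimethylsilyloxy)-2-methylpropyl]-3-hydroxy-8-methyl-3,5,7-tris(3-methylbut-2-enyl)-8-(4-methylpent-3-enyl)cyclooctane-2,4-dione (ring numbering) | CC(C)=CCC[C@]1(C)[C@@H](CC=C(C)C)C[C@H](CC=C(C)C)C(=O)[C@](O)(CC=C(C)C)C(=O)C1C(O[Si](C)(C)C(C)(C)C)C(C)C | intermediate
35 | (3R,5S,7S,8R)-3-hydroxy-1-(1-hydroxy-2-methylpropyl)-8-methyl-3,5,7-tris(3-methylbut-2-enyl)-8-(4-methylpent-3-enyl)cyclooctane-2,4-dione (ring numbering) | CC(C)=CCC[C@]1(C)[C@@H](CC=C(C)C)C[C@H](CC=C(C)C)C(=O)[C@](O)(CC=C(C)C)C(=O)C1C(O)C(C)C | intermediate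
36 | hyphenrone F, (2R,4R,5R,6S,8S)-2-hydroxy-5-methyl-2,6,8-tris(3-methylbut-2-enyl)-5-(4-methylpent-3-enyl)-4-(2-methylpropanoyl)cyclooctane-1,3-dione | CC(C)=CCC[C@]1(C)[C@@H](CC=C(C)C)C[C@H](CC=C(C)C)C(=O)[C@](O)(CC=C(C)C)C(=O)[C@H]1C(=O)C(C)C | target

**Step count and risks**

Total step count: 17. Longest linear sequence: 14 steps (6 to 36 through steps 2–4 and 7–17).

Steps most likely to fail:

Step 7. The hindered alkyl(vinyl)ketene may dimerise, or the acid chloride may acylate the ketene acetal on carbon, faster than the cycloaddition. Ring closure of the zwitterion also has no facial bias at C5, so half of the material is the unwanted epimer and the separation may be difficult. The fallback sets out from acid 8 and comes back at 18. Acid 8 would be converted with (COCl)2 and catalytic DMF into (3E)-7-methylocta-3,6-dienoyl chloride F1. Dehydrochlorination of F1 with Et3N in the presence of 16 should pass through the less hindered [(1E)-5-methylhexa-1,4-dienyl]ketene F2 to (6R,7R)-6,7-dimethyl-1-[(1E)-5-methylhexa-1,4-dienyl]-5,8-dioxaspiro[3.4]octan-2-one F3. Both C5 epimers of F3 are usable because C5 is deprotonated next. The C5–prenyl bond would then be made on the ring by asymmetric allylic alkylation: the lithium dienolate of F3 (LiN(SiMe3)2, THF, −78 °C; the C5 hydrogen is both α to the ketone and allylic) would react with 30 under Pd2(dba)3 and a C2-symmetric chiral diphosphine ligand. C5 would thus come under catalyst control in place of a separation, giving 18.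

Step 9. The inside 4-methylpent-3-enyl chain crowds the boat, so heterolytic C2–C5 fragmentation of the alkoxide to an enone and an allyl anion, followed by stepwise re-closure, may compete with the concerted shift and erode the C7/C8 configuration. The enolate may also equilibrate toward C3 before it is trapped. The fallback sets out from 21 and comes back at 24. Cyclobutanol 21 would be silylated with N-(trimethylsilyl)imidazole to the trimethylsilyl ether of 21 F4. Heating F4 in toluene at 80–110 °C in base-washed glassware should bring about the neutral thermal Cope rearrangement of the cis-1,2-dialkenylcyclobutane through the same boat. No alkoxide is present that could fragment, and the silyl enol ether 24 is delivered directly and regiospecifically.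

Step 14. Facial selectivity of oxygen transfer to the C3 enolate rests only on the conformation of the eight-membered ring and may be poor or may favour the wrong face. The fallback sets out from 29 and comes back at 33; it reverses the order in which the C–O and C–C bonds at C3 are made, so that the group entering last on the preferred face is the prenyl group and not the oxygen. The sodium enolate of 29 (NaH, THF, 0 °C) would be benzoyloxylated with dibenzoyl peroxide to the 3-benzoyloxy derivative of 29 F5. Palladium-catalysed prenylation of F5 with 30 (Pd(PPh3)4, Et3N, THF) would give the 3-benzoyloxy-3-prenyl enedione F6. Mild methanolysis of F6 (K2CO3 cat., MeOH, 0 °C) would then release the tertiary alcohol 33.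

Further compounds
F1 | step 7 | (3E)-7-methylocta-3,6-dienoyl chloride | CC(C)=CC/C=C/CC(Cl)=O
F2 | step 7 | [(1E)-5-methylhexa-1,4-dienyl]ketene, (3E)-7-methylocta-1,3,6-trien-1-one | CC(C)=CC/C=C/C=C=O
F3 | step 7 | (6R,7R)-6,7-dimethyl-1-[(1E)-5-methylhexa-1,4-dienyl]-5,8-dioxaspiro[3.4]octan-2-one (both C1 epimers) | O=C1CC2(O[C@H](C)[C@@H](C)O2)C1/C=C/CC=C(C)C
F4 | step 9 | trimethylsilyl ether of 21 | CC(C)=CCC/C(C)=C\[C@@]1(O[Si](C)(C)C)CC2(O[C@H](C)[C@@H](C)O2)[C@@]1(CC=C(C)C)/C=C/CC=C(C)C
F5 | step 14 | 3-benzoyloxy derivative of 29 | O=C1C(C(O[Si](C)(C)C(C)(C)C)C(C)C)[C@](C)(CCC=C(C)C)[C@@H](CC=C(C)C)/C=C(/CC=C(C)C)C(=O)C1OC(=O)c1ccccc1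
F6 | step 14 | 3-benzoyloxy-3-prenyl enedione (benzoate of 33) | CC(C)=CCC[C@]1(C)[C@@H](CC=C(C)C)/C=C(/CC=C(C)C)C(=O)[C@](OC(=O)c2ccccc2)(CC=C(C)C)C(=O)C1C(O[Si](C)(C)C(C)(C)C)C(C)C
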